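## Retrosynthetic overview

1. The target is achiral. Its only rings are two benzene rings, ring A (2,6-dimethoxyphenyl) and ring B (4-hydroxyphenyl). Both are bought, so no ring is formed in the route.
2. Key disconnection: ketone carbon C1 to methylene C2, read as a retro-hydroacylation. This gives 2,6-dimethoxybenzaldehyde and 4-(oct-7-en-1-yl)phenol. After traceless condensation with 2-amino-3-picoline, the formyl carbon reacts with reversed polarity as a rhodium-bound iminoacyl group.
3. Enabling feature: C1 sits on a ring A carbon whose two ortho carbons both bear OMe, so there is no ortho C–H and the aldehyde has no alpha hydrogen. C2–C3 is the unbranched CH2–CH2 end of the chain, which is the footprint of a terminal vinyl group after anti-Markovnikov C–H addition.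
4. Second disconnection: ring B carbon C4 to chain carbon C9. This is a B-alkyl Suzuki–Miyaura coupling of 4-iodophenol with the borane obtained by mono-hydroboration of octa-1,7-diene with 9-BBN.
5. No protecting group and no redox adjustment is used, and the last step delivers the free phenol ketone directly.

Key step: step 3

Remark: the SMILES holds no stereocentre and no double-bond geometry, so no stereochemical control is required anywhere in the route.

## Route

Step 1
Reactants: 1 octa-1,7-diene; 2 9-borabicyclo[3.3.1]nonane (9-BBN)
Product: 3 9-(oct-7-en-1-yl)-9-borabicyclo[3.3.1]nonane
Conditions: 1 (4 equiv), 2 (0.5 M in THF, added dropwise), THF, 0 °C to rt; THF and excess 1 removed in vacuo under Ar, residue used directly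
Reagents that add atoms: none
Why: Hydroboration with 9-BBN should place boron on the terminal carbon of a monosubstituted alkene for steric reasons, and because the two vinyl groups of 1 are equivalent and do not sense each other, a large excess of the cheap, volatile diene should make the mono-adduct statistically dominant.

Step 2
Reactants: 3 9-(oct-7-en-1-yl)-9-borabicyclo[3.3.1]nonane; 4 4-iodophenol
Product: 5 4-(oct-7-en-1-yl)phenol
Conditions: 3 (1.3 equiv), PdCl2(dppf) (3 mol %), 3 M aq NaOH (3.5 equiv), THF, 60 °C; aq NH4Cl work-up
Reagents that add atoms: none
Why: In this B-alkyl Suzuki–Miyaura coupling hydroxide turns 3 into a borate that hands its primary alkyl group to the arylpalladium iodide formed from 4, the wide bite angle of dppf favours reductive elimination over beta-hydride elimination, the iodide keeps oxidative addition to zerovalent palladium fast although the ring is a phenoxide under the conditions, and the remote vinyl group is a much poorer partner for arylpalladium than the borate.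

Step 3
Reactants: 5 4-(oct-7-en-1-yl)phenol; 6 2,6-dimethoxybenzaldehyde; 7 3-methylpyridin-2-amine (2-amino-3-picoline, traceless directing group)
Product: 10 1-(2,6-dimethoxyphenyl)-9-(4-hydroxyphenyl)nonan-1-one, via picolyl aldimine 8 (not isolated), via picolyl ketimine 9 (not isolated)
Conditions: 6, 7 (1.05 equiv), PhCO2H (10 mol %), toluene, reflux, azeotropic removal of water; then 5 (1.3 equiv), RhCl(PPh3)3 (5 mol %), 130 °C, sealed vessel; then 1 M HCl, THF, rt
Reagents that add atoms: water, O
Why: Acid-catalysed condensation of 6 with 7 gives aldimine 8, whose pyridine nitrogen (turned toward the formyl hydrogen by the 3-methyl group) delivers monovalent rhodium into the imidoyl C–H bond to form a five-membered N,C-chelated iminoacyl hydride of trivalent rhodium, so that the normally electrophilic formyl carbon becomes the metal-bound donor partner. The vinyl group of 5 then inserts into Rh–H with rhodium at the terminal carbon, C–C reductive elimination gives ketimine 9, and aqueous acid hydrolyses 9 to 10 and returns 7. The closest known reaction type is the chelation-assisted intermolecular hydroacylation (hydroiminoacylation followed by hydrolysis) of 1-alkenes with aromatic aldehydes under RhCl(PPh3)3 and 2-amino-3-picoline, which gives linear alkyl aryl ketones. No ring is closed and no stereocentre is created. The step needs linear over branched regioselectivity, which the unbranched monosubstituted alkene and the crowded rhodium centre should secure, and it needs coupling to outrun decarbonylation, which is secured because an iminoacyl ligand has no CO to extrude and the full equivalent of 7 leaves little free aldehyde. Ring A helps in three ways, since its two ortho carbons carry OMe and leave no ortho C–H for the imine-directed ortho-alkylation open to aromatic ketimines under this catalyst, 6 has no alpha hydrogen and cannot self-condense under amine and acid, and a methoxy oxygen can bind rhodium in a hemilabile way; the free phenol of ring B is a weaker acid than the benzoic acid additive and should take no part.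

## Compound list

1 | octa-1,7-diene | C=CCCCCC=C | starting material
2 | 9-borabicyclo[3.3.1]nonane (9-BBN, sold as the dimer or as a THF solution) | B1C2CCCC1CCC2 | starting material
3 | 9-(oct-7-en-1-yl)-9-borabicyclo[3.3.1]nonane | C=CCCCCCCB1C2CCCC1CCC2 | intermediate
4 | 4-iodophenol | Oc1ccc(I)cc1 | starting material
5 | 4-(oct-7-en-1-yl)phenol | C=CCCCCCCc1ccc(O)cc1 | intermediate
6 | 2,6-dimethoxybenzaldehyde | COc1cccc(OC)c1C=O | starting material
7 | 3-methylpyridin-2-amine (2-amino-3-picoline) | Cc1cccnc1N | starting material
8 | (E)-1-(2,6-dimethoxyphenyl)-N-(3-methylpyridin-2-yl)methanimine | COc1cccc(OC)c1/C=N/c1ncccc1C | intermediate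
9 | 4-{9-(2,6-dimethoxyphenyl)-9-[(3-methylpyridin-2-yl)imino]nonyl}phenol (C=N geometry not defined) | COc1cccc(OC)c1C(CCCCCCCCc1ccc(O)cc1)=Nc1ncccc1C | intermediate
10 | 1-(2,6-dimethoxyphenyl)-9-(4-hydroxyphenyl)nonan-1-one | COc1cccc(OC)c1C(=O)CCCCCCCCc1ccc(O)cc1 | target

## Step count and risks

Total step count: 3
Longest linear sequence: 3 (1 to 3 to 5 to 10)

Steps most likely to fail:

**1. Step 3.**
- **What may go wrong:** Condensation of the electron-rich, doubly ortho-substituted aldehyde with the weakly nucleophilic aminopyridine may be incomplete. C–H insertion at the crowded imidoyl carbon may be slow. In that case rhodium hydride migration of the terminal double bond along the chain, and decarbonylation of residual free aldehyde with poisoning of the catalyst by CO, could overtake the coupling.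
- **Fallback:** It sets out from 5 and comes back at 10. It makes the same C1–C2 bond from a nucleophilic alkyl metal and an acyl chloride instead of by C–H activation. Compound 5 is silylated (TBSCl, imidazole, DMF) to tert-butyldimethyl[4-(oct-7-en-1-yl)phenoxy]silane F1. Hydrozirconation with Cp2Zr(H)Cl in THF places the metal on the terminal carbon and gives chlorobis(cyclopentadienyl){8-[4-(tert-butyldimethylsilyloxy)phenyl]octyl}zirconium F2. This is acylated in the same flask with commercial 2,6-dimethoxybenzoyl chloride under CuBr·SMe2 catalysis to give 9-[4-(tert-butyldimethylsilyloxy)phenyl]-1-(2,6-dimethoxyphenyl)nonan-1-one F3. TBAF in THF then frees the phenol and gives 10.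

**2. Step 1.**
- **What may go wrong:** The mono-adduct may be hydroborated a second time at its remaining vinyl group (statistical over-addition). The air-sensitive borane may also be oxidised or hydrolysed while the excess diene is stripped.
- **Fallback:** It sets out from 4 and comes back at 5. The chain comes from a monofunctional C8 building block, so no desymmetrisation is needed. Commercial 8-bromooct-1-ene is treated with zinc dust and LiCl in THF to give oct-7-en-1-ylzinc bromide F4. This is added slowly to 4 with Pd(OAc)2 and SPhos in THF. In this Negishi coupling C–C bond formation is expected to be faster than protonation of the alkylzinc by the phenol, and the product is 5.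

**3. Step 2.**
- **What may go wrong:** Oxidative addition to the electron-rich iodophenoxide may be sluggish. That would leave time for Heck-type arylation of the free vinyl group, double-bond migration by palladium hydride, and protodeboronation of the borate.
- **Fallback:** It sets out from 4 and comes back at 5. It reverses the roles of the partners (aryl nucleophile, alkyl electrophile) and uses no palladium. Compound 4 is silylated (TBSCl, imidazole, DMF) to tert-butyl(4-iodophenoxy)dimethylsilane F5. Magnesium turnings in THF convert it into [4-(tert-butyldimethylsilyloxy)phenyl]magnesium iodide F6. Copper-catalysed Kumada-type alkylation with commercial 8-bromooct-1-ene (Li2CuCl4 cat., THF, 0 °C) gives tert-butyldimethyl[4-(oct-7-en-1-yl)phenoxy]silane F1. TBAF in THF then gives 5.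

## Further compounds

F1 | step 3 | tert-butyldimethyl[4-(oct-7-en-1-yl)phenoxy]silane | C=CCCCCCCc1ccc(O[Si](C)(C)C(C)(C)C)cc1
F2 | step 3 | chlorobis(cyclopentadienyl){8-[4-(tert-butyldimethylsilyloxy)phenyl]octyl}zirconium | Cl[Zr](CCCCCCCCc1ccc(O[Si](C)(C)C(C)(C)C)cc1)(C1C=CC=C1)C1C=CC=C1
F3 | step 3 | 9-[4-(tert-butyldimethylsilyloxy)phenyl]-1-(2,6-dimethoxyphenyl)nonan-1-one | COc1cccc(OC)c1C(=O)CCCCCCCCc1ccc(O[Si](C)(C)C(C)(C)C)cc1
F4 | step 1 | oct-7-en-1-ylzinc bromide | C=CCCCCCC[Zn]Br
F5 | step 2 | tert-butyl(4-iodophenoxy)dimethylsilane | CC(C)(C)[Si](C)(C)Oc1ccc(I)cc1
F6 | step 2 | [4-(tert-butyldimethylsilyloxy)phenyl]magnesium iodide | CC(C)(C)[Si](C)(C)Oc1ccc([Mg]I)cc1
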